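**Retrosynthetic overview**

1. The 14‑acetate is removed, then the ten‑membered ring and the butenolide are opened together at C7–C8. The forward step is a rhodium‑catalysed addition of the vinylic C8–H of an E‑enoic acid to a tethered Z‑enal, followed by lactonisation (seco enal acid 25).
2. 25 is cut at C2–C3: titanium‑catalysed enantioselective addition of the zinc reagent from Z‑iodide 20 to cyclohexenone aldehyde 13; the tiglate comes from acylation.
3. 13 comes from cross‑metathesis of an allyl group with methacrylate 12, the enone from a singlet‑oxygen ene/Kornblum–DeLaMare sequence, and the cyclohexene 6 from a catalytic enantioselective Diels–Alder reaction of dienal 3 with silyloxydiene 5.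
4. 20 comes from but‑2‑yn‑1‑ol via the Z‑vinyl iodide, a vinyl cross‑coupling and hydroboration–iodination.
5. Ring order: six‑membered carbocycle first (step 3); ten‑membered carbocycle and butenolide last, in one operation (step 15).

Convention: position labels follow the target skeleton. C1 is the quaternary ring‑fusion carbon (Me‑15), C2 the tiglate carbinol, C3/C4 methylenes, C5(Me‑16)=C6, C7 the lactone carbinol, C8=C17(Me‑19), C18 the lactone carbonyl, C9 a methylene, C10 the ring‑fusion CH, C11(Me‑20)=C12, C13 the ketone, C14 the acetate carbinol.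

Assumption: the (S)‑oxazaborolidinium catalyst of step 3 delivers the diene to the Re face of the α‑carbon (C1) of enal 3, and the (R)‑Cpx rhodium catalyst of step 15 gives the 7R lactone. If either sense is found reversed, the mirror‑image catalyst is used and nothing else changes.

Cpx = C2‑symmetric cyclopentadienyl fused through two CH2 groups to the 2,2'‑positions of (R)‑3,3'‑dimethoxy‑1,1'‑binaphthyl.

**Route**

Step 1
Reactants: 1 (E)-3-ethoxy-2-methylprop-2-enal
Product: 3 (E)-2-methylhexa-2,5-dienal, via magnesium alkoxide 2 (not isolated)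
Conditions: CH2=CHCH2MgBr (1.1 equiv), THF, −78 °C; then 1 M HCl, 0 °C
Reagents that add atoms: allylmagnesium bromide (C=CC[Mg]Br); water (O)
Why: Grignard 1,2‑addition to the vinylogous‑ester aldehyde followed by acid hydrolysis of the enol ether with allylic transposition gives the thermodynamically favoured E‑enal, whose geometry later fixes the trans relation of C2 and C9; no stereocentre is formed.

Step 2
Reactants: 4 (E)-pent-2-enal
Product: 5 (1E,3E)-1-(tert-butyldimethylsilyloxy)penta-1,3-diene
Conditions: TBSOTf, Et3N, Et2O, 0 °C to rt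
Reagents that add atoms: tert-butyldimethylsilyl triflate (CC(C)(C)[Si](C)(C)OS(=O)(=O)C(F)(F)F)
Why: Soft γ‑enolisation and O‑silylation (silyl dienol ether formation) gives mainly the 1E,3E diene, and only this isomer can adopt the s‑cis geometry needed in step 3.

Step 3
Reactants: 3 (E)-2-methylhexa-2,5-dienal; 5 (1E,3E)-1-(tert-butyldimethylsilyloxy)penta-1,3-diene
Product: 6 (1S,2R,5S,6R)-6-allyl-2-(tert-butyldimethylsilyloxy)-1,5-dimethylcyclohex-3-ene-1-carbaldehyde
Conditions: (S)-B-(o-tolyl) diphenylprolinol oxazaborolidine·Tf2NH (20 mol %), CH2Cl2, −78 to −40 °C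
Reagents that add atoms: none
Why: In this cationic oxazaborolidine‑catalysed enantioselective Diels–Alder reaction the 1‑silyloxy group makes C11 the nucleophilic diene terminus so that C11 bonds to the enal β‑carbon C10 and C14 to C1 (ortho rule), the E‑enal puts C2 and C9 trans, endo approach of the formyl group puts the C14 oxygen cis to C2, and the catalyst shields one enal face and so sets the absolute configuration at C1, C10 and C14 (C11 is erased in step 4).

Step 4
Reactants: 6 (1S,2R,5S,6R)-6-allyl-2-(tert-butyldimethylsilyloxy)-1,5-dimethylcyclohex-3-ene-1-carbaldehyde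
Product: 9 (1S,2S,6R)-6-allyl-2-(tert-butyldimethylsilyloxy)-1,5-dimethyl-3-oxocyclohex-4-ene-1-carbaldehyde, via allylic hydroperoxide 7 (not isolated), via peroxyacetate 8 (not isolated)
Conditions: O2, hν (visible LED), tetraphenylporphyrin (1 mol %), Ac2O, pyridine, DMAP (5 mol %), CH2Cl2, 0 °C to rt
Reagents that add atoms: dioxygen (O=O)
Why: A Schenck ene reaction of singlet oxygen on the ring alkene abstracts the tertiary allylic C11–H rather than the deactivated C14–H geminal to the silyloxy group, and in situ acetylation with Kornblum–DeLaMare fragmentation of the hydroperoxide gives the transposed enone, while the monosubstituted allyl alkene is inert and the only stereocentre touched (C11) becomes sp2.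

Step 5
Reactants: 10 2-(trimethylsilyl)ethanol; 11 methacryloyl chloride
Product: 12 2-(trimethylsilyl)ethyl methacrylate
Conditions: Et3N, DMAP (cat.), CH2Cl2, 0 °C to rt
Reagents that add atoms: none
Why: Acylation of the alcohol by the acid chloride (nucleophilic acyl substitution) gives the fluoride‑cleavable ester that will supply C17, C18 and C19.

Step 6
Reactants: 9 (1S,2S,6R)-6-allyl-2-(tert-butyldimethylsilyloxy)-1,5-dimethyl-3-oxocyclohex-4-ene-1-carbaldehyde; 12 2-(trimethylsilyl)ethyl methacrylate
Product: 13 2-(trimethylsilyl)ethyl (E)-4-[(1R,5S,6S)-5-(tert-butyldimethylsilyloxy)-6-formyl-2,6-dimethyl-4-oxocyclohex-2-en-1-yl]-2-methylbut-2-enoate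
Conditions: Hoveyda–Grubbs second-generation catalyst [RuCl2(H2IMes)(=CH-C6H4-2-OiPr)] (5 mol %), 12 (8 equiv), CH2Cl2, 40 °C
Reagents that add atoms: none
Why: Olefin cross‑metathesis of the terminal allyl alkene with a 1,1‑disubstituted acrylate gives the E‑trisubstituted enoate under thermodynamic control, with the enone and the aldehyde as spectators.

Step 7
Reactants: 14 but-2-yn-1-ol
Product: 16 (Z)-3-iodobut-2-en-1-ol, via alkenylalanate 15 (not isolated)
Conditions: NaAlH2(OCH2CH2OMe)2, THF, 0 °C to rt; then I2, −78 to 0 °C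
Reagents that add atoms: iodine (II)
Why: Hydroxyl‑directed trans‑hydroalumination of the propargylic alcohol places aluminium on C5 in a five‑membered alanate, and iodinolysis with retention gives the Z‑vinyl iodide that defines the C5=C6 geometry.

Step 8
Reactants: 16 (Z)-3-iodobut-2-en-1-ol
Product: 17 (Z)-tert-butyl[(3-iodobut-2-en-1-yl)oxy]dimethylsilane
Conditions: TBSCl, imidazole, CH2Cl2, 0 °C to rt
Reagents that add atoms: tert-butyldimethylsilyl chloride (CC(C)(C)[Si](C)(C)Cl)
Why: Standard imidazole‑promoted silylation protects the C7 oxygen for the organometallic steps that follow.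

Step 9
Reactants: 17 (Z)-tert-butyl[(3-iodobut-2-en-1-yl)oxy]dimethylsilane
Product: 18 (Z)-tert-butyldimethyl[(3-methylpenta-2,4-dien-1-yl)oxy]silane
Conditions: CH2=CHMgBr (1.5 equiv), Pd(PPh3)4 (5 mol %), THF, 0 °C to rt
Reagents that add atoms: vinylmagnesium bromide (C=C[Mg]Br)
Why: Palladium‑catalysed Kumada–Corriu cross‑coupling of the alkenyl iodide proceeds with retention of the Z geometry and brings in C3 and C4.

Step 10
Reactants: 18 (Z)-tert-butyldimethyl[(3-methylpenta-2,4-dien-1-yl)oxy]silane
Product: 20 (Z)-tert-butyl[(5-iodo-3-methylpent-2-en-1-yl)oxy]dimethylsilane, via alkylborane 19 (not isolated)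
Conditions: 9-BBN, THF, 0 °C to rt; then NaOMe, I2, MeOH, 0 °C
Reagents that add atoms: iodine (II)
Why: 9‑BBN hydroborates only the monosubstituted vinyl group at its CH2 terminus, and base‑induced iodinolysis of the primary B–C bond (Brown iodination) gives the homoallylic iodide without touching the Z‑trisubstituted alkene.

Step 11
Reactants: 13 2-(trimethylsilyl)ethyl (E)-4-[(1R,5S,6S)-5-(tert-butyldimethylsilyloxy)-6-formyl-2,6-dimethyl-4-oxocyclohex-2-en-1-yl]-2-methylbut-2-enoate; 20 (Z)-tert-butyl[(5-iodo-3-methylpent-2-en-1-yl)oxy]dimethylsilane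
Product: 22 (2S)-alcohol in which the CHO of 13 has become CH(OH)–CH2CH2–C(CH3)=CH–CH2OTBS (5Z), via dialkylzinc 21 (not isolated)
Conditions: 20 (2.5 equiv), Et2Zn (neat), CuI (0.3 mol %), 55 °C, then evaporation; 13, Ti(OiPr)4 (2 equiv), (1R,2R)-1,2-bis(trifluoromethanesulfonamido)cyclohexane (8 mol %), toluene, −20 °C; 1 M HCl work-up
Reagents that add atoms: none
Why: Iodine–zinc exchange gives the functionalised dialkylzinc, and its titanium bis(sulfonamide)‑catalysed enantioselective 1,2‑addition reacts only with the aldehyde, the (1R,2R) ligand directing the alkyl group to the Si face so that C2 is formed S under reagent control while the enone and ester are untouched.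

Step 12
Reactants: 22 (2S)-alcohol from step 11
Product: 23 2-O-tiglate of 22
Conditions: (E)-2-methylbut-2-enoyl chloride, pyridine, DMAP (20 mol %), CH2Cl2, 0 to 40 °C
Reagents that add atoms: (E)-2-methylbut-2-enoyl chloride (C/C=C(\C)C(Cl)=O)
Why: DMAP‑catalysed acylation of the hindered secondary alcohol occurs with retention at C2, pyridine being used instead of a trialkylamine to avoid ketene‑mediated deconjugation of the acyl chloride.

Step 13
Reactants: 23 2-O-tiglate of 22
Product: 24 seco dihydroxy acid (free C7–OH and C14–OH; free C18 acid)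
Conditions: TBAF (6 equiv), AcOH (3 equiv), THF, 0 °C to rt
Reagents that add atoms: none
Why: Fluoride cleaves both silyl ethers and triggers β‑elimination of the 2‑(trimethylsilyl)ethyl ester in one operation, with acetic acid buffering to suppress tiglate migration and epimerisation at C14.

Step 14
Reactants: 24 seco dihydroxy acid
Product: 25 seco enal acid (C7 aldehyde on the 5Z alkene)
Conditions: PhI(OAc)2 (1.2 equiv), TEMPO (10 mol %), CH2Cl2, 0 °C to rt
Reagents that add atoms: none
Why: The TEMPO/PhI(OAc)2 oxidation is selective for the primary allylic alcohol over the hindered secondary α‑ketol, tolerates the free acid and gives the Z‑enal without isomerisation.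

Step 15
Reactants: 25 seco enal acid
Product: 27 14-O-deacetyl target (macrocyclic butenolide with free C14–OH), via hydroxy acid 26 (not isolated)
Conditions: [(R)-CpxRh(C2H4)2] (10 mol %), (BzO)2 (10 mol %), PivOH (30 mol %), 4 Å MS, ClCH2CH2Cl (1 mM, slow addition of 25), 50 °C
Reagents that add atoms: none
Why: Proposed new method: a chiral cyclopentadienyl complex of trivalent rhodium should activate, by carboxylate‑assisted concerted metalation–deprotonation, the vinylic C8–H that lies cis to the carboxyl group of the E‑2‑methyl‑2‑enoic acid to give a five‑membered rhodacycle, insert the tethered C7 aldehyde into the Rh–C8 bond (forming the C7–C8 bond and the ten‑membered ring) and release the γ‑hydroxy acid 26 by protonolysis, whose irreversible lactonisation to the butenolide drives the otherwise reversible carbonyl insertion, with the chiral Cp ligand selecting the enal face to set C7 as R; the closest known reactions are the rhodium‑catalysed coupling of benzoic acids or benzimidates with aldehydes to give phthalides, the rhodium‑catalysed vinylic C–H annulation of acrylic acids with alkynes and alkenes, and chiral‑Cp rhodium C–H additions to aldehydes, none of which has been used to close a medium ring or with an enoic acid and an enal.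

Step 16
Reactants: 27 14-O-deacetyl target
Product: 28 (1R,2S,5Z,7R,10R,14S)-14-acetoxy-13-oxo-2-(tigloyloxy)briara-5,8(17),11-trien-18,7-olide (CNP0218548.3)
Conditions: Ac2O, pyridine, DMAP (10 mol %), CH2Cl2, 0 °C
Reagents that add atoms: acetic anhydride (CC(=O)OC(C)=O)
Why: DMAP‑catalysed acetylation of the remaining secondary alcohol with retention at C14 completes the target under conditions mild enough to leave the C7–H and C14–H untouched.

**Compound list**

1 | (E)-3-ethoxy-2-methylprop-2-enal | CCO/C=C(\C)C=O | starting material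
2 | bromomagnesium (E)-1-ethoxy-2-methylhexa-1,5-dien-3-olate (racemic at the carbinol carbon) | CCO/C=C(\C)C(CC=C)O[Mg]Br | intermediate
3 | (E)-2-methylhexa-2,5-dienal | O=C/C(C)=C/CC=C | intermediate
4 | (E)-pent-2-enal | CC/C=C/C=O | starting material
5 | (1E,3E)-1-(tert-butyldimethylsilyloxy)penta-1,3-diene | C/C=C/C=C/O[Si](C)(C)C(C)(C)C | intermediate
6 | (1S,2R,5S,6R)-6-allyl-2-(tert-butyldimethylsilyloxy)-1,5-dimethylcyclohex-3-ene-1-carbaldehyde (CHO, OTBS and 5-methyl cis to each other; allyl trans to CHO) | C[C@]1(C=O)[C@H](CC=C)[C@@H](C)C=C[C@H]1O[Si](C)(C)C(C)(C)C | intermediate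
7 | 6-allyl-2-(tert-butyldimethylsilyloxy)-3-hydroperoxy-1,5-dimethylcyclohex-4-ene-1-carbaldehyde (C1, C2, C6 as in 6; OOH trans to OTBS) | C[C@]1(C=O)[C@H](CC=C)C(C)=C[C@H](OO)[C@H]1O[Si](C)(C)C(C)(C)C | intermediate
8 | peroxyacetate of 7 (OOH replaced by OOAc) | C[C@]1(C=O)[C@H](CC=C)C(C)=C[C@H](OOC(C)=O)[C@H]1O[Si](C)(C)C(C)(C)C | intermediate
9 | (1S,2S,6R)-6-allyl-2-(tert-butyldimethylsilyloxy)-1,5-dimethyl-3-oxocyclohex-4-ene-1-carbaldehyde | C[C@]1(C=O)[C@H](CC=C)C(C)=CC(=O)[C@H]1O[Si](C)(C)C(C)(C)C | intermediate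
10 | 2-(trimethylsilyl)ethanol | C[Si](C)(C)CCO | starting material
11 | methacryloyl chloride | CC(=C)C(Cl)=O | starting material
12 | 2-(trimethylsilyl)ethyl methacrylate | CC(=C)C(=O)OCC[Si](C)(C)C | intermediate
13 | 2-(trimethylsilyl)ethyl (E)-4-[(1R,5S,6S)-5-(tert-butyldimethylsilyloxy)-6-formyl-2,6-dimethyl-4-oxocyclohex-2-en-1-yl]-2-methylbut-2-enoate | C[C@]1(C=O)[C@H](C/C=C(\C)C(=O)OCC[Si](C)(C)C)C(C)=CC(=O)[C@H]1O[Si](C)(C)C(C)(C)C | intermediate
14 | but-2-yn-1-ol | CC#CCO | starting material
15 | sodium cyclic alkenylalanate (five-membered O–Al–C=C ring from 14; two 2-methoxyethoxy groups on Al) | [Na+].CC1=CCO[Al-]1(OCCOC)OCCOC | intermediate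
16 | (Z)-3-iodobut-2-en-1-ol | C/C(I)=C/CO | intermediate
17 | (Z)-tert-butyl[(3-iodobut-2-en-1-yl)oxy]dimethylsilane | C/C(I)=C/CO[Si](C)(C)C(C)(C)C | intermediate
18 | (Z)-tert-butyldimethyl[(3-methylpenta-2,4-dien-1-yl)oxy]silane | C=C/C(C)=C\CO[Si](C)(C)C(C)(C)C | intermediate
19 | 9-[(Z)-5-(tert-butyldimethylsilyloxy)-3-methylpent-3-en-1-yl]-9-borabicyclo[3.3.1]nonane | CC(C)(C)[Si](C)(C)OC/C=C(C)\CCB1C2CCCC1CCC2 | intermediate
20 | (Z)-tert-butyl[(5-iodo-3-methylpent-2-en-1-yl)oxy]dimethylsilane | ICC/C(C)=C\CO[Si](C)(C)C(C)(C)C | intermediate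
21 | bis[(Z)-5-(tert-butyldimethylsilyloxy)-3-methylpent-3-en-1-yl]zinc | CC(C)(C)[Si](C)(C)OC/C=C(C)\CC[Zn]CC/C(C)=C\CO[Si](C)(C)C(C)(C)C | intermediate
22 | (2S)-alcohol: 13 in which CHO has become CH(OH)–CH2CH2–C(CH3)=CH–CH2OTBS (5Z); ring centres as in 13 | C[C@]1([C@@H](O)CC/C(C)=C\CO[Si](C)(C)C(C)(C)C)[C@H](C/C=C(\C)C(=O)OCC[Si](C)(C)C)C(C)=CC(=O)[C@H]1O[Si](C)(C)C(C)(C)C | intermediate
23 | 2-O-tiglate of 22 | C[C@]1([C@@H](OC(=O)/C(C)=C/C)CC/C(C)=C\CO[Si](C)(C)C(C)(C)C)[C@H](C/C=C(\C)C(=O)OCC[Si](C)(C)C)C(C)=CC(=O)[C@H]1O[Si](C)(C)C(C)(C)C | intermediate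
24 | seco dihydroxy acid: 23 without both TBS groups and the trimethylsilylethyl group (C7–OH, C14–OH, C18 acid) | C[C@]1([C@@H](OC(=O)/C(C)=C/C)CC/C(C)=C\CO)[C@H](C/C=C(\C)C(O)=O)C(C)=CC(=O)[C@H]1O | intermediate
25 | seco enal acid: 24 with C7 oxidised to the aldehyde (5Z enal; 8E enoic acid) | C[C@]1([C@@H](OC(=O)/C(C)=C/C)CC/C(C)=C\C=O)[C@H](C/C=C(\C)C(O)=O)C(C)=CC(=O)[C@H]1O | intermediate
26 | ten-membered (7R)-hydroxy acid: C7–C8 bond formed; C7–OH and C18 acid cis on C8=C17 (8Z); other centres as in 28 | C/C=C(\C)C(=O)O[C@H]1CC/C(C)=C\[C@@H](O)/C(=C(/C)C(O)=O)C[C@@H]2C(C)=CC(=O)[C@@H](O)[C@@]12C | intermediate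
27 | 14-O-deacetyl target: macrocyclic butenolide with free C14–OH; all stereocentres as in 28 | C/C=C(\C)C(=O)O[C@H]1CC/C(C)=C\[C@H]2OC(=O)C(C)=C2C[C@@H]2C(C)=CC(=O)[C@@H](O)[C@@]12C | intermediate
28 | (1R,2S,5Z,7R,10R,14S)-14-acetoxy-13-oxo-2-(tigloyloxy)briara-5,8(17),11-trien-18,7-olide (CNP0218548.3) | C/C=C(\C)C(=O)O[C@H]1CC/C(C)=C\[C@H]2OC(=O)C(C)=C2C[C@@H]2C(C)=CC(=O)[C@@H](OC(C)=O)[C@@]12C | target

**Step count and risks**

Total step count: 16.
Longest linear sequence: 10 steps (steps 1, 3, 4, 6, 11, 12, 13, 14, 15, 16; the branch from 14 through steps 7–10 is equally long).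

The three steps most likely to fail:

**Step 15 (the proposed rhodium C–H macro‑annulation).** Risks: the carbonyl insertion may be too slow for an unactivated β,β‑disubstituted enal, the ten‑membered ring may not close in competition with oligomerisation, or the wrong C7 epimer may form. The fallback uses known chemistry, sets out from 9 and comes back at 27. Aldehyde 9 is coupled with zinc reagent 21 exactly as in step 11 to give the allyl alcohol F1, which is acylated as in step 12 to give the tiglate F2. Cross‑metathesis of the allyl group of F2 with methyl 2‑(acetoxymethyl)acrylate (same ruthenium catalyst as step 6) gives the allylic acetate enoate F3. HF·pyridine removes both silyl groups to give the diol F4, and TEMPO/PhI(OAc)2 gives the enal F5. Pd(PPh3)4/InI umpolung (Barbier‑type) allylation then closes the ten‑membered ring at C7–C8, and the resulting alkoxide lactonises onto the methyl ester to give the α‑methylene lactone F6. C7 is under substrate control here and the minor epimer is removed; both C8 epimers are usable. RhCl3·3H2O in hot ethanol finally moves the exocyclic double bond into the ring to give 27.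

**Step 3 (Diels–Alder reaction).** Risks: a trisubstituted enal and a 1,4‑disubstituted diene are a demanding pair, and turnover or enantioselectivity of the chiral acid may be poor. The fallback separates ring construction from absolute stereocontrol; it sets out from 3 and 5 and comes back at 22. The cycloaddition is promoted with Me2AlCl (CH2Cl2, −78 °C) to give racemic endo adduct, that is 6 together with its mirror image F7. Steps 4 and 6 are run on the racemate, giving 9 with its mirror image F8 and 13 with its mirror image F9. In step 11 the chiral titanium catalyst sets C2 as S in both enantiomers, so the racemate becomes 22 and the diastereomeric alcohol F10, which is removed by chromatography (resolution by catalyst‑controlled diastereomer formation).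

**Step 11 (fragment union at the neopentyl aldehyde).** Risks: the α‑quaternary aldehyde may add the dialkylzinc slowly or with low selectivity, and the step needs an excess of 20. The fallback changes the bond that joins the fragments from C2–C3 to C4–C5; it sets out from 13 and comes back at 23. Asymmetric Nozaki–Hiyama–Kishi vinylation of 13 (vinyl bromide, CrCl2, NiCl2 cat., chiral sulfonamide ligand) gives the vinyl carbinol F11, which is acylated as in step 12 to give the tiglate F12. 9‑BBN hydroboration of the vinyl group gives the alkylborane F13. B‑alkyl Suzuki–Miyaura coupling of F13 with vinyl iodide 17 (PdCl2(dppf), AsPh3, Cs2CO3, DMF/THF/H2O, rt) proceeds with retention of the Z geometry and gives 23.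

**Further compounds**

F1 | step 15 | allyl alcohol: 9 after addition of 21 to the aldehyde (2S; allyl group kept) | C[C@]1([C@@H](O)CC/C(C)=C\CO[Si](C)(C)C(C)(C)C)[C@H](CC=C)C(C)=CC(=O)[C@H]1O[Si](C)(C)C(C)(C)C
F2 | step 15 | 2-O-tiglate of F1 | C[C@]1([C@@H](OC(=O)/C(C)=C/C)CC/C(C)=C\CO[Si](C)(C)C(C)(C)C)[C@H](CC=C)C(C)=CC(=O)[C@H]1O[Si](C)(C)C(C)(C)C
F3 | step 15 | allylic acetate enoate: F2 with the allyl group converted to CH2–CH=C(CH2OAc)–CO2Me | C[C@]1([C@@H](OC(=O)/C(C)=C/C)CC/C(C)=C\CO[Si](C)(C)C(C)(C)C)[C@H](C/C=C(\COC(C)=O)C(=O)OC)C(C)=CC(=O)[C@H]1O[Si](C)(C)C(C)(C)C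
F4 | step 15 | diol: F3 without both TBS groups | C[C@]1([C@@H](OC(=O)/C(C)=C/C)CC/C(C)=C\CO)[C@H](C/C=C(\COC(C)=O)C(=O)OC)C(C)=CC(=O)[C@H]1O
F5 | step 15 | enal: F4 with C7 oxidised to the aldehyde | C[C@]1([C@@H](OC(=O)/C(C)=C/C)CC/C(C)=C\C=O)[C@H](C/C=C(\COC(C)=O)C(=O)OC)C(C)=CC(=O)[C@H]1O
F6 | step 15 | macrocyclic α-methylene γ-lactone (7R; C8–H, both C8 epimers; exocyclic C17=CH2; free C14–OH) | C/C=C(\C)C(=O)O[C@H]1CC/C(C)=C\[C@H]2OC(=O)C(=C)C2C[C@@H]2C(C)=CC(=O)[C@@H](O)[C@@]12C
F7 | step 3 | mirror image of 6 | C[C@@]1(C=O)[C@@H](CC=C)[C@H](C)C=C[C@@H]1O[Si](C)(C)C(C)(C)C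
F8 | step 3 | mirror image of 9 | C[C@@]1(C=O)[C@@H](CC=C)C(C)=CC(=O)[C@@H]1O[Si](C)(C)C(C)(C)C
F9 | step 3 | mirror image of 13 | C[C@@]1(C=O)[C@@H](C/C=C(\C)C(=O)OCC[Si](C)(C)C)C(C)=CC(=O)[C@@H]1O[Si](C)(C)C(C)(C)C
F10 | step 3 | diastereomer of 22 formed from F9 (ring centres inverted; C2 still S) | C[C@@]1([C@@H](O)CC/C(C)=C\CO[Si](C)(C)C(C)(C)C)[C@@H](C/C=C(\C)C(=O)OCC[Si](C)(C)C)C(C)=CC(=O)[C@@H]1O[Si](C)(C)C(C)(C)C
F11 | step 11 | vinyl carbinol: 13 with CHO converted to (S)-CH(OH)–CH=CH2 | C[C@]1([C@@H](O)C=C)[C@H](C/C=C(\C)C(=O)OCC[Si](C)(C)C)C(C)=CC(=O)[C@H]1O[Si](C)(C)C(C)(C)C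
F12 | step 11 | 2-O-tiglate of F11 | C[C@]1([C@@H](OC(=O)/C(C)=C/C)C=C)[C@H](C/C=C(\C)C(=O)OCC[Si](C)(C)C)C(C)=CC(=O)[C@H]1O[Si](C)(C)C(C)(C)C
F13 | step 11 | B-alkyl-9-BBN from F12 (boron on C4) | C[C@]1([C@@H](OC(=O)/C(C)=C/C)CCB2C3CCCC2CCC3)[C@H](C/C=C(\C)C(=O)OCC[Si](C)(C)C)C(C)=CC(=O)[C@H]1O[Si](C)(C)C(C)(C)C
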